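# Proposed synthesis of (M)-bisoflavolin C: anodic cross-dehydrodimerisation of two daidzein mono-ethers, then axis transcription through a chiral diol bridge

## Analysis of the target

(M)-Bisoflavolin C (9) is the dehydro-dimer of daidzein (1): two 3-aryl-4H-chromen-4-one units held together by a single aryl–aryl bond. Unit 1 consists of benzo ring A, pyranone ring C and pendant ring B (locants C2–C8a and C1'–C6'). Unit 2 consists of benzo ring D, pyranone ring E and a pendant 4-hydroxyphenyl ring (locants C2''–C8a'' and C1'''–C6'''). The inter-unit bond runs from C3' of ring B to C8'' of ring D.

The feature on which the route is built is that both carbons of this bond stand ortho to a free phenol (C4'–OH on ring B, C7''–OH on ring D), and C8'' lies between the two oxygen-bearing carbons C7'' and C8a''. This is the bond an ortho,ortho phenol coupling makes, and the two hydroxyls that direct such a coupling flank the axis.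

There is no stereogenic centre. The only stereogenic element is the C3'–C8'' axis, M-configured. Its ortho positions carry three oxygen substituents (O4', O7'', ring oxygen O1'' on C8a'') and one hydrogen, so the rotational barrier is expected to be modest. The axis must therefore be set late and kept cold afterwards.

Sensitive functions are the four phenols of two kinds (the 7-hydroxyls are vinylogous acids, pKa near 7; the 4'-hydroxyls are ordinary phenols, pKa near 10), the chromone C2 positions (opened by hydroxide and amines) and the C2=C3 enone bonds (reducible).

The difficulty is threefold:
- forming one hetero-bond between two nearly identical electron-rich monomers at C3' and C8'' and not at C6'', C3''' or oxygen;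
- telling four hydroxyl groups apart;
- imposing and keeping the M twist on a weakly hindered axis.

## Retrosynthetic reasoning

**9 ⇒ 8.** Four C–O bonds are cut in the last step: the two ether bonds of an anti-pentane-2,4-diyl bridge spanning O4' and O7'', the isopropyl ether on O7 and the methyl ether on O4'''. The free biphenol axis is too weakly hindered to be carried through several steps, whereas in 8 it is locked inside a nine-membered ring whose two stereocentres dictate the sense of twist. O4' and O7'' are the only pair of atoms from which a three-carbon chain can reach across the axis. The forward step has to cleave all four ethers under one set of cold Lewis-acidic conditions; for that reason three of the oxygens carry secondary alkyl groups and the fourth an unhindered anisole methyl.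

**8 ⇒ 7 ⇒ 5 + 6.** The two O–C(sp3) bonds of the bridge are cut. In the forward direction two Mitsunobu etherifications, each with inversion, turn the anti-diol 6 into an anti-diether; the second one closes the nine-membered ring. Because the axis of 5 and 7 still rotates, ring closure can select the atropisomer that keeps both methyl groups outside the ring, so the stereocentres of 6 are transcribed into the axis. This needs a precursor with exactly two free hydroxyls, on O4' and O7'', and with the distal oxygens masked. That is the substitution pattern of 5.

**5 ⇒ 2 + 3 (key disconnection).** The C3'–C8'' bond is cut into two C–H bonds. It is the only bond between the units, and cutting it here reduces the problem to two mono-ethers of 1, one made in one step and one purchased. Each partner carries one free phenol, on the ring that must react and ortho to the carbon that must bond. The hydroxyls that direct the coupling are the same ones that later take the bridge, so no protecting-group change lies between the key step and the stereo-defining step. The forward reaction, an anodic dehydrogenative cross-coupling in a fluorinated alcohol medium, must oxidise ring B of 2 selectively and have the resulting radical intercepted by C8'' of 3 rather than by a second molecule of 2. No halogen, boron or metal has to be installed. The risk of the route is concentrated in this step.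

**2 ⇒ 1.** The O7–isopropyl bond is cut. The acidic 7-hydroxyl of 1 is alkylated selectively in the forward direction. Compounds 3 and 6 are commercial.

## Alternatives that were turned down

**Alternative 1:** the textbook disconnection of the same C3'–C8'' bond into a halide and a boronate. The forward key step is a Suzuki–Miyaura coupling of the fully methylated 8''-iodide A1 with the 3'-boronate A2 (Pd(PPh3)4, aqueous carbonate) to the tetramethyl ether A3, followed by global demethylation. Turned down because:
- it needs two regioselective halogenations, exhaustive O-methylation and a borylation before the bond can be made;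
- the coupling joins a doubly ortho-oxygenated, electron-rich iodide to an ortho-alkoxy boronate, where oxidative addition is slow and protodeboronation competes;
- A3 carries four indistinguishable methyl ethers, so the two oxygens flanking the axis cannot be addressed and the axis cannot be set without further selective deprotection.

The sequence is longer than the chosen one by at least three steps and solves nothing that the chosen route leaves open.

**Alternative 2:** disconnection of both pyranone rings C and E (O1–C2 and C2–C3 in each unit) from a biaryl bis-deoxybenzoin A4. The forward key step is a double formylative annulation (one-carbon electrophile with a Lewis acid) that closes both heterocycles at once. Turned down because: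
- A4 still contains the critical biaryl bond, which would have to be made by a cross-coupling on protected fragments;
- two different Friedel–Crafts acylations are then needed to install the two ketones;
- the annulation runs hot under strong Lewis acid, so the axis ends up equilibrated, with no handle left to correct it.

The step count would roughly double.

**Alternative 3:** ring D carried as a saturated ring and aromatised late. C8'' sits between two oxygenated carbons and maps onto C2 of cyclohexane-1,3-dione A5. The forward key step is a palladium-catalysed α-arylation of A5 with the ring B bromide A6 (Pd(OAc)2, bulky biarylphosphine, K3PO4) to the 2-aryl-1,3-dione A7, followed by construction of ring E on the dione and dehydrogenation. This solves the regiochemistry at C8'' cleanly. It was turned down because: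
- the whole second isoflavone (C-acylation at the α'-carbon in competition with O-acylation, formylative ring closure, dehydrogenation) must then be built on a non-aromatic ring;
- the base-sensitive chromone of unit 1 must survive enolate chemistry;
- the axis is again left uncontrolled.

Key step: step 2

**Assumption:** SMILES has no symbol for a biaryl axis, so the target is taken as the M atropisomer about C3'–C8'' (CIP lead atoms C4' and C8a'', i.e. a positive C4'–C3'–C8''–C7'' dihedral angle); the axis is assumed to persist at or below ambient temperature and to equilibrate on heating. In the list below the descriptor M is carried by the names of 8 and 9.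

## Route

Step 1
Reactants: 1 daidzein
Product: 2 7-O-isopropyldaidzein
Conditions: 2-bromopropane (1.3 equiv), K2CO3 (1.1 equiv), DMF, 60 °C
Reagents that add atoms: 2-bromopropane, CC(C)Br
Why: Williamson ether synthesis; one equivalent of carbonate should ionise only the vinylogous-acid 7-OH (pKa near 7) and leave the 4'-OH (pKa near 10) protonated, so alkylation is expected at O7, as in the standard isopropylation of 7-hydroxyisoflavones.

Step 2
Reactants: 2 7-O-isopropyldaidzein; 3 formononetin
Product: 5 7-O-isopropyl-4'''-O-methylbisoflavolin C (axis not fixed), via cyclohexadienone tautomer 4 (not isolated)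
Conditions: undivided cell, boron-doped diamond anode, Pt cathode, 2.8 mA cm−2, 2.0 F per mol of 2, 3 (3 equiv), [Et3NMe][MeOSO3] (0.1 M), HFIP/MeOH 82:18, 50 °C
Reagents that add atoms: none
Why: Anodic dehydrogenative phenol–phenol cross-coupling to a non-symmetric 2,2'-biphenol, the known boron-doped-diamond/HFIP protocol, applied here to two hydroxyisoflavones. Proton-coupled one-electron oxidation should take place at the only easily oxidised site present, the ring B 4'-OH of 2 (O7 of 2 is alkylated, and the 7-OH of 3 sits on an acyl-conjugated ring with a clearly higher oxidation potential), giving a phenoxyl radical with spin density at C3'/C5'. C8'' of 3, the carbon between O7'' and O1'' and the position at which 7-hydroxyisoflavones take electrophiles, adds to C3'; loss of a second electron and a proton gives dienone 4, which tautomerises to 5, while the platinum cathode reduces HFIP to H2 in preference to the chromone carbonyls. No ring is closed. The C3'–C8'' axis is created without stereocontrol and remains free to equilibrate in 5; it is fixed in step 4. Hetero- over homo-coupling is to be secured by keeping 2 limiting against a three-fold excess of recoverable 3, by the low current density and by HFIP hydrogen bonding, which lowers the nucleophilicity of the partner being oxidised. Attack through C8'' and not C6'' or the anisole ring follows from the double ortho-oxygen activation of C8'' and from the absence of a free hydroxyl on the anisole ring, and C–C rather than C–O coupling is the normal outcome in HFIP. The step joins the two halves from two C–H bonds and leaves exactly O4'–H and O7''–H free at the axis, which is what steps 3 and 4 require.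

Step 3
Reactants: 5 7-O-isopropyl-4'''-O-methylbisoflavolin C; 6 anti-pentane-2,4-diol (enantiomer chosen for the required twist in 8)
Product: 7 O7''-(syn-4-hydroxypentan-2-yl) monoether of 5
Conditions: 6 (5 equiv), PPh3 (1.2 equiv), DIAD (1.2 equiv), THF, 0 °C to rt
Reagents that add atoms: none
Why: Mitsunobu etherification; the more acidic 7''-OH should be the phenol that protonates the betaine and reacts, the excess of 6 suppresses double arylation of the diol, and SN2 displacement inverts the reacting carbinol carbon while the second carbinol keeps its configuration.

Step 4
Reactants: 7 O7''-(syn-4-hydroxypentan-2-yl) monoether of 5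
Product: 8 (M)-O4',O7''-(anti-pentane-2,4-diyl)-bridged 7-O-isopropyl-4'''-O-methylbisoflavolin C
Conditions: PPh3 (3 equiv), DIAD (3 equiv), toluene, 0.005 M, slow addition of 7, 50 °C
Reagents that add atoms: none
Why: Intramolecular Mitsunobu etherification by the 4'-OH with inversion, closing the nine-membered 1,5-dioxonine ring; this is the known use of a chiral pentane-2,4-diyl tether to control a biaryl axis. The axis of 7 rotates at this temperature, and in the twist conformation of the ring the bridge can keep both methyl groups outside the ring only with one sign of the C4'–C3'–C8''–C7'' dihedral angle, made positive by the choice of tether enantiomer; that atropisomer (M) should therefore both close faster and be the more stable diastereomer. This conformational argument rests on a hand-built model of the ring, not on a computed or measured structure.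

Step 5
Reactants: 8 (M)-O4',O7''-(anti-pentane-2,4-diyl)-bridged 7-O-isopropyl-4'''-O-methylbisoflavolin C
Product: 9 (M)-bisoflavolin C
Conditions: BBr3 (10 equiv), CH2Cl2, −78 to 0 °C; MeOH then H2O at −20 °C
Reagents that add atoms: none
Why: Lewis-acid cleavage of aryl alkyl ethers; the three secondary alkyl–oxygen bonds (isopropyl and both bridge carbons) should cleave well below 0 °C and the unhindered anisole methyl at 0 °C, so the axis is released only in the cold and no bond at the axis is touched.

## Compound list

1 | daidzein, 7-hydroxy-3-(4-hydroxyphenyl)-4H-chromen-4-one | O=c1c(-c2ccc(O)cc2)coc2cc(O)ccc12 | starting material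
2 | 7-O-isopropyldaidzein, 3-(4-hydroxyphenyl)-7-(propan-2-yloxy)-4H-chromen-4-one | CC(C)Oc1ccc2c(c1)occ(-c1ccc(O)cc1)c2=O | intermediate
3 | formononetin, 7-hydroxy-3-(4-methoxyphenyl)-4H-chromen-4-one | COc1ccc(cc1)-c1coc2cc(O)ccc2c1=O | starting material
4 | cyclohexa-2,4-dienone tautomer of 5 (C3' sp3, C4'=O; configuration at C3' not controlled) | CC(C)Oc1ccc2c(c1)occ(C1=CC(C(=O)C=C1)c1c(O)ccc3c(=O)c(-c4ccc(OC)cc4)coc13)c2=O | intermediate (not isolated)
5 | 7-O-isopropyl-4'''-O-methylbisoflavolin C, 3-{4-hydroxy-3-[7-hydroxy-3-(4-methoxyphenyl)-4-oxo-4H-chromen-8-yl]phenyl}-7-(propan-2-yloxy)-4H-chromen-4-one, axis not fixed | CC(C)Oc1ccc2c(c1)occ(-c1ccc(O)c(c1)-c1c(O)ccc3c(=O)c(-c4ccc(OC)cc4)coc13)c2=O | intermediate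
6 | anti-pentane-2,4-diol (one enantiomer; its stereocentres are left unspecified in the SMILES here and in 7, 8, F3–F5 and F7) | CC(O)CC(C)O | starting material
7 | O7''-(syn-4-hydroxypentan-2-yl) monoether of 5 | CC(C)Oc1ccc2c(c1)occ(-c1ccc(O)c(c1)-c1c(OC(C)CC(C)O)ccc3c(=O)c(-c4ccc(OC)cc4)coc13)c2=O | intermediate
8 | (M)-O4',O7''-(anti-pentane-2,4-diyl)-bridged 7-O-isopropyl-4'''-O-methylbisoflavolin C; O4' and O7'' joined by CH(CH3)–CH2–CH(CH3), nine-membered 1,5-dioxonine ring containing C4', C3', C8'' and C7'' | CC(C)Oc1ccc2c(c1)occ(-c1ccc3c(c1)-c1c(ccc4c(=O)c(-c5ccc(OC)cc5)coc14)OC(C)CC(C)O3)c2=O | intermediate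
9 | (M)-bisoflavolin C | O=c1c(-c2ccc(O)c(-c3c(O)ccc4c(=O)c(-c5ccc(O)cc5)coc34)c2)coc2cc(O)ccc12 | target

## Step count and least certain steps

Total step count: 5. Longest linear sequence: 5 steps, from 1 through 2, 5, 7 and 8 to 9; 3 and 6 are purchased.

**Step 2 (key step).** The most likely failure is homo-coupling of the oxidised partner through ring B outrunning the hetero-coupling, because ring D of 3 is an acyl-deactivated nucleophile. Attack through C6'' or through the anisole ring, C–O coupling, and further oxidation of the product biphenol are secondary risks.

The fallback sets out from 2 and 3 and comes back to the route at 8, using known tether-first chemistry: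
- iodination of 3 at C8'' (N-iodosuccinimide, DMF) to 8-iodoformononetin F1;
- iodination of 2 ortho to its free phenol (N-iodosuccinimide, catalytic TsOH, MeCN, 0 °C) to 3'-iodo-7-O-isopropyldaidzein F2;
- Mitsunobu etherification of F1 with excess 6 to the iodo monoether F3;
- a second Mitsunobu reaction of F3 with F2 to the diiodo diether F4;
- intramolecular Ullmann coupling of F4 (activated copper powder, DMF, 130 °C), which forms C3'–C8'' inside the tether and should give 8 with the axis steered by the bridge (from the required enantiomer of 6) as in step 4.

**Step 4.** Closure of a nine-membered ring at a secondary carbon may lose to intermolecular etherification or to elimination of the activated alcohol. The axial induction may also be incomplete. Its sense is set to M by choosing between the two enantiomers of the tether reagent, which are equally available.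

The fallback sets out from 5 and comes back at 9. Global ether cleavage of 5 (BBr3, CH2Cl2, rt) gives the M/P mixture of bisoflavolin C F6. This is separated in the cold on a chiral stationary phase (amylose tris(3,5-dimethylphenylcarbamate)). The P-enriched fraction is re-equilibrated by warming and recycled.

**Step 5.** Cleavage of the anisole methyl needs about 0 °C, and partial rotation about the freed axis during that time would erode the atropisomeric purity. Secondary carbocations from the bridge could also alkylate the phenol rings.

The fallback sets out from 8 and comes back at 9. With the axis still locked, the methyl group is removed first by methyl-selective SN2 dealkylation (NaSEt, DMF, 100 °C, acidic work-up to re-close any opened chromone), giving the bridged 4'''-phenol F7. The final release then needs only secondary-ether cleavage (BCl3, CH2Cl2, −78 to −20 °C).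

**Step 3.** Imperfect discrimination between the two phenols of 5 is harmless, because the bridge is C2-symmetric. Over-reaction to bis-ethers or to diol-linked dimers would cost material.

The fallback sets out from 5 and 6 and comes back at 8. Diol 6, of the sense that gives 8, is converted into anti-pentane-2,4-diyl dimethanesulfonate F5 (MsCl, Et3N, CH2Cl2). Compound 5 is then annulated with F5 in one operation (Cs2CO3, DMF, 60 °C, high dilution). Two SN2 displacements with inversion give the same bridge and bypass 7.

## Further compounds

F1 | step 2 | 8-iodoformononetin, 7-hydroxy-8-iodo-3-(4-methoxyphenyl)-4H-chromen-4-one | COc1ccc(cc1)-c1coc2c(I)c(O)ccc2c1=O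
F2 | step 2 | 3'-iodo-7-O-isopropyldaidzein, 3-(4-hydroxy-3-iodophenyl)-7-(propan-2-yloxy)-4H-chromen-4-one | CC(C)Oc1ccc2c(c1)occ(-c1ccc(O)c(I)c1)c2=O
F3 | step 2 | 7-[(syn-4-hydroxypentan-2-yl)oxy]-8-iodo-3-(4-methoxyphenyl)-4H-chromen-4-one | COc1ccc(cc1)-c1coc2c(I)c(OC(C)CC(C)O)ccc2c1=O
F4 | step 2 | anti-pentane-2,4-diyl diether joining O4' of F2 and O7 of F1 (diiodide) | CC(C)Oc1ccc2c(c1)occ(-c1ccc(OC(C)CC(C)Oc3ccc4c(=O)c(-c5ccc(OC)cc5)coc4c3I)c(I)c1)c2=O
F5 | step 3 | anti-pentane-2,4-diyl dimethanesulfonate | CC(OS(C)(=O)=O)CC(C)OS(C)(=O)=O
F6 | step 4 | bisoflavolin C as M/P mixture about C3'–C8'' | O=c1c(-c2ccc(O)c(-c3c(O)ccc4c(=O)c(-c5ccc(O)cc5)coc34)c2)coc2cc(O)ccc12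
F7 | step 5 | (M)-O4',O7''-(anti-pentane-2,4-diyl)-bridged 7-O-isopropylbisoflavolin C (free 4'''-OH) | CC(C)Oc1ccc2c(c1)occ(-c1ccc3c(c1)-c1c(ccc4c(=O)c(-c5ccc(O)cc5)coc14)OC(C)CC(C)O3)c2=O
A1 | alternative 1 | 8-iodo-7-methoxy-3-(4-methoxyphenyl)-4H-chromen-4-one | COc1ccc(cc1)-c1coc2c(I)c(OC)ccc2c1=O
A2 | alternative 1 | 7-methoxy-3-[4-methoxy-3-(4,4,5,5-tetramethyl-1,3,2-dioxaborolan-2-yl)phenyl]-4H-chromen-4-one | COc1ccc2c(c1)occ(-c1ccc(OC)c(c1)B1OC(C)(C)C(C)(C)O1)c2=O
A3 | alternative 1 | tetra-O-methylbisoflavolin C | COc1ccc2c(c1)occ(-c1ccc(OC)c(c1)-c1c(OC)ccc3c(=O)c(-c4ccc(OC)cc4)coc13)c2=O
A4 | alternative 2 | 1-(2,4-dihydroxyphenyl)-2-{3-[2,6-dihydroxy-3-(4-hydroxyphenylacetyl)phenyl]-4-hydroxyphenyl}ethan-1-one | O=C(Cc1ccc(O)c(c1)-c1c(O)ccc(C(=O)Cc2ccc(O)cc2)c1O)c1ccc(O)cc1O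
A5 | alternative 3 | cyclohexane-1,3-dione | O=C1CCCC(=O)C1
A6 | alternative 3 | 3-(3-bromo-4-methoxyphenyl)-7-methoxy-4H-chromen-4-one | COc1ccc2c(c1)occ(-c1ccc(OC)c(Br)c1)c2=O
A7 | alternative 3 | 2-[2-methoxy-5-(7-methoxy-4-oxo-4H-chromen-3-yl)phenyl]cyclohexane-1,3-dione | COc1ccc2c(c1)occ(-c1ccc(OC)c(c1)C1C(=O)CCCC1=O)c2=O
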